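## Retrosynthetic overview

- The two esters go on last: tiglate at C8, then senecioate at C9, onto an 8α-hydroxy-9-ketone whose C2 carbonyl is masked as a dioxolane; C9 is reduced from the convex face between the two acylations.
- Ring B (C5–C10) is opened at C7–C8 by a retro carbonyl-ene reaction, giving a prenyl chain on C5 and a C9-keto-C8-aldehyde on C10; these trace back to a C6 aldehyde on C5 and a protected C8,C9-diol on C10.
- The strategy rests on ring A (C1–C5, C10): three contiguous stereocentres, C4 (methyl), quaternary C5 (methyl) and C10–H, with the C2 carbonyl para to C5. This is the retron of a Diels–Alder reaction that makes C3–C4 and C5–C10 from tiglic aldehyde and a 2-silyloxydiene.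
- The diene comes from (R)-glyceraldehyde acetonide by olefination and enol silylation. Ring A is formed first (step 3), ring B second (step 10).

Key step: step 3

Assumption: atoms carry eremophilane numbers (C14 on C5, C15 on C4, both β; C11–C13 = isopropenyl), and the (R)-configured oxazaborolidinium catalyst is taken to leave the α-Si face of bound tiglic aldehyde open, as the formyl C–H···O binding model for α-substituted enals predicts.

## Route

Step 1
Reactants: 1 (R)-glyceraldehyde acetonide; 2 dimethyl (2-oxopropyl)phosphonate
Product: 3 (S,E)-4-(2,2-dimethyl-1,3-dioxolan-4-yl)but-3-en-2-one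
Conditions: K2CO3, H2O/THF, 0 °C → rt
Reagents that add atoms: none
Why: Horner–Wadsworth–Emmons olefination with a stabilised β-ketophosphonate anion gives the (E)-enone, and the mild carbonate base does not epimerise the α-alkoxy aldehyde.

Step 2
Reactants: 3 enone
Product: 4 (S,E)-{[4-(2,2-dimethyl-1,3-dioxolan-4-yl)buta-1,3-dien-2-yl]oxy}triisopropylsilane
Conditions: TIPSOTf, Et3N, CH2Cl2, 0 °C
Reagents that add atoms: triisopropylsilyl triflate, CC(C)[Si](OS(=O)(=O)C(F)(F)F)(C(C)C)C(C)C
Why: Soft enolisation of the methyl ketone (silyl triflate and amine) deprotonates the CH3 group and gives the cross-conjugated 2-silyloxydiene with the (E)-alkene intact; the bulky TIPS enol ether is chosen because it must survive steps 3 to 7.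

Step 3
Reactants: 5 tiglic aldehyde, (E)-2-methylbut-2-enal; 4 silyloxydiene
Product: 6 (1R,2S,6S)-2-[(4S)-2,2-dimethyl-1,3-dioxolan-4-yl]-1,6-dimethyl-4-(triisopropylsilyloxy)cyclohex-3-ene-1-carbaldehyde (ring A; formyl carbon = C6, dioxolane carbons = C9 and C8)
Conditions: (R)-3,3-diphenyl-1-(o-tolyl)tetrahydro-1H,3H-pyrrolo[1,2-c][1,3,2]oxazaborole (20 mol%), HNTf2 (17 mol%), CH2Cl2, −78 → −40 °C
Reagents that add atoms: none
Why: The enal, bound through its carbonyl oxygen to the cationic boron with the formyl C–H held against the ring oxygen, reacts in a concerted but asynchronous normal-demand [4+2]: the silyloxy group makes C3 the nucleophilic diene terminus, so C3–C4 (to the enal β-carbon) forms first and the congested C5–C10 bond closes last, which fixes the regiochemistry with the enol ether at C1=C2. The closest known reaction type is the oxazaborolidinium-catalysed Diels–Alder reaction of α-substituted enals with 2-silyloxydienes. Ring A is closed by this intermolecular cycloaddition, both σ bonds being made suprafacially on each partner. At C4 and C5 the (E)-geometry of the dienophile is retained, so C14 and C15 end up cis; at C10 the endo orientation of the formyl group places C9 cis to C6, the future cis ring fusion; the aryl groups of the catalyst block one face of the s-trans enal so that the diene adds to the α-Si face, giving (4S,5R,10S) in eremophilane numbering, while C9 is carried in from 1. The step needs regio-, endo- and face-selectivity, which come from the 2-silyloxy group, from secondary overlap with the activated formyl group and from the catalyst, respectively. Because C9 is a fixed stereocentre, any adduct with the antipodal ring A is a diastereomer and is removed by chromatography before C9 is oxidised in step 9.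

Step 4
Reactants: 6 ring A aldehyde
Product: 7 C5-vinyl compound (CHO of 6 replaced by CH=CH2, C6=C7; other groups and stereocentres as in 6)
Conditions: Ph3PCH3Br, KN(SiMe3)2, THF, 0 °C → rt
Reagents that add atoms: methyltriphenylphosphonium bromide, C[P+](c1ccccc1)(c1ccccc1)c1ccccc1.[Br-]
Why: Wittig methylenation with the smallest unstabilised ylide works on hindered aldehydes; the aldehyde has no α-hydrogen, so nothing can epimerise, and the silyl enol ether and acetonide are stable to base.

Step 5
Reactants: 7 C5-vinyl compound
Product: 9 primary alcohol (C5–CH2–CH2OH, hydroxyl on C7), via B-alkyl-9-BBN borane 8 (not isolated)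
Conditions: 9-BBN, THF, 0 °C → rt; then 3 M NaOH, 30% H2O2, 0 °C
Reagents that add atoms: 9-BBN, B1C2CCCC1CCC2 (boron and carbocycle, kept in 8 only); hydrogen peroxide, OO
Why: Hydroboration–oxidation with the bulky dialkylborane is anti-Markovnikov and should take the monosubstituted alkene much faster than the hindered trisubstituted silyl enol ether, which also tolerates the brief cold basic peroxide work-up.

Step 6
Reactants: 9 primary alcohol
Product: 10 aldehyde (C5–CH2–CHO, C7 aldehyde)
Conditions: Dess–Martin periodinane, pyridine, CH2Cl2, 0 °C → rt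
Reagents that add atoms: none
Why: Dess–Martin oxidation buffered with pyridine is neutral enough to leave the silyl enol ether and the acetonide untouched.

Step 7
Reactants: 10 aldehyde
Product: 11 prenyl compound (C5–CH2–CH=C(CH3)2, C7=C11)
Conditions: i-PrPPh3I, n-BuLi, THF, 0 °C; then 10, −78 °C → rt
Reagents that add atoms: isopropyltriphenylphosphonium iodide, CC(C)[P+](c1ccccc1)(c1ccccc1)c1ccccc1.[I-]
Why: Wittig olefination with isopropylidenetriphenylphosphorane converts the aldehyde into the trisubstituted prenyl alkene, the ene donor for ring B; addition at low temperature limits enolisation of the aldehyde.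

Step 8
Reactants: 11 prenyl compound
Product: 12 C2 ethylene ketal with free C8,C9-diol
Conditions: ethylene glycol (20 equiv), CSA (10 mol%), 4 Å MS, CH2Cl2, rt
Reagents that add atoms: ethylene glycol, OCCO
Why: Acid-catalysed transketalisation: C-protonation of the silyl enol ether at C1 gives an oxocarbenium ion that glycol traps as the dioxolane, and the acetonide is passed on to the excess glycol; the C2 dioxolane is degenerate under these conditions, and the only intramolecular ketal the freed diol could form is a strained 2,7-dioxabicyclo[2.2.1]heptane that excess glycol should outcompete.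

Step 9
Reactants: 12 ketal diol
Product: 13 C9-keto-C8-aldehyde (used crude after azeotropic drying)
Conditions: (COCl)2, DMSO, CH2Cl2, −78 °C; then i-Pr2NEt, −78 → −40 °C
Reagents that add atoms: none
Why: Swern oxidation takes both carbinols of a 1,2-diol to the 1,2-dicarbonyl without cleaving the C8–C9 bond; the hindered base and low temperature are chosen to keep the C10 hydrogen, now α to a ketone, in place.

Step 10
Reactants: 13 keto aldehyde
Product: 14 2,2-ethylenedioxy-8α-hydroxy-10βH-eremophil-11-en-9-one (cis-decalin; 7β-isopropenyl)
Conditions: Sc(OTf)3 (10 mol%), 4 Å MS, CH2Cl2, −78 → −20 °C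
Reagents that add atoms: none
Why: Two-point binding of the 1,2-dicarbonyl to scandium activates the aldehyde for an intramolecular carbonyl-ene reaction of the citronellal-to-isopulegol kind, in which C7 bonds to C8 through a chair-like transition state while a methyl hydrogen passes to the aldehyde oxygen and leaves the isopropenyl group; with the carbonyl oxygen and the alkene both pseudo-equatorial in the steroid-like chair (C14 equatorial on ring B, C15 equatorial on ring A), C7 and C8 should be set trans to each other and in the required sense relative to C5 and C10.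

Step 11
Reactants: 14 hydroxy ketone
Product: 15 8α-tiglate of 14
Conditions: (E)-2-methylbut-2-enoyl chloride, pyridine, DMAP (cat.), CH2Cl2, 0 °C → rt
Reagents that add atoms: tigloyl chloride, C/C=C(\C)C(Cl)=O
Why: DMAP-catalysed acylation of the equatorial C8 hydroxyl; the more hindered acyl group goes onto the more accessible alcohol, the weak base spares the C10 hydrogen, and C8 is already in its more stable equatorial configuration.

Step 12
Reactants: 15 keto tiglate
Product: 16 2,2-ethylenedioxy-9α-hydroxy-8α-tigloyloxy-10βH-eremophil-11-ene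
Conditions: LiBH(s-Bu)3, THF, −78 °C; AcOH quench at −78 °C
Reagents that add atoms: none
Why: The bulky hydride attacks the C9 ketone along the equatorial path from the convex face, because the axial path is blocked by C4 of the folded cis-decalin, and so should give the axial 9α-alcohol cis to the 8-ester; the hindered tiglate and the ketal are inert at −78 °C, and the cold acidic quench forestalls acyl migration.

Step 13
Reactants: 16 hydroxy tiglate
Product: 17 2,2-ethylenedioxy-9α-senecioyloxy-8α-tigloyloxy-10βH-eremophil-11-ene
Conditions: 3-methylbut-2-enoyl chloride, pyridine, DMAP (1 equiv), CH2Cl2, 0 °C → rt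
Reagents that add atoms: 3-methylbut-2-enoyl chloride, CC(C)=CC(Cl)=O
Why: Acylation of the axial C9 hydroxyl via the acylpyridinium; pyridine rather than a trialkylamine avoids deconjugation of the senecioyl unit through a vinylketene.

Step 14
Reactants: 17 diester ketal
Product: 18 CNP0181050.1, 9α-senecioyloxy-8α-tigloyloxy-10βH-eremophil-11-en-2-one
Conditions: 1 M aq. HCl, THF, rt
Reagents that add atoms: water, O
Why: Mild acid hydrolysis of the dioxolane frees the C2 ketone; the two enoate esters and the isopropenyl group tolerate dilute acid at room temperature, and the ketone has no epimerisable α-stereocentre.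

## Compound list

1 | (R)-2,2-dimethyl-1,3-dioxolane-4-carbaldehyde | O=C[C@H]1COC(C)(C)O1 | starting material
2 | dimethyl (2-oxopropyl)phosphonate | CC(=O)CP(=O)(OC)OC | starting material
3 | (S,E)-4-(2,2-dimethyl-1,3-dioxolan-4-yl)but-3-en-2-one | CC(=O)/C=C/[C@H]1COC(C)(C)O1 | intermediate
4 | (S,E)-{[4-(2,2-dimethyl-1,3-dioxolan-4-yl)buta-1,3-dien-2-yl]oxy}triisopropylsilane | C=C(O[Si](C(C)C)(C(C)C)C(C)C)/C=C/[C@H]1COC(C)(C)O1 | intermediate
5 | tiglic aldehyde, (E)-2-methylbut-2-enal | C/C=C(\C)C=O | starting material
6 | (1R,2S,6S)-2-[(4S)-2,2-dimethyl-1,3-dioxolan-4-yl]-1,6-dimethyl-4-(triisopropylsilyloxy)cyclohex-3-ene-1-carbaldehyde | O=C[C@@]1(C)[C@H](C=C(O[Si](C(C)C)(C(C)C)C(C)C)C[C@@H]1C)[C@H]2COC(C)(C)O2 | intermediate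
7 | C5-vinyl analogue of 6 | C=C[C@@]1(C)[C@H](C=C(O[Si](C(C)C)(C(C)C)C(C)C)C[C@@H]1C)[C@H]2COC(C)(C)O2 | intermediate
8 | B-alkyl-9-BBN adduct of 7 (boron on C7) | C1CC2CCCC(C1)B2CC[C@@]3(C)[C@H](C=C(O[Si](C(C)C)(C(C)C)C(C)C)C[C@@H]3C)[C@H]4COC(C)(C)O4 | intermediate
9 | primary alcohol, C5–CH2CH2OH | OCC[C@@]1(C)[C@H](C=C(O[Si](C(C)C)(C(C)C)C(C)C)C[C@@H]1C)[C@H]2COC(C)(C)O2 | intermediate
10 | aldehyde, C5–CH2CHO | O=CC[C@@]1(C)[C@H](C=C(O[Si](C(C)C)(C(C)C)C(C)C)C[C@@H]1C)[C@H]2COC(C)(C)O2 | intermediate
11 | prenyl compound, C5–CH2CH=C(CH3)2 | CC(C)=CC[C@@]1(C)[C@H](C=C(O[Si](C(C)C)(C(C)C)C(C)C)C[C@@H]1C)[C@H]2COC(C)(C)O2 | intermediate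
12 | C2 ethylene ketal, C8,C9-diol | CC(C)=CC[C@@]1(C)[C@H](CC2(C[C@@H]1C)OCCO2)[C@H](O)CO | intermediate
13 | C9-keto-C8-aldehyde | CC(C)=CC[C@@]1(C)[C@H](CC2(C[C@@H]1C)OCCO2)C(=O)C=O | intermediate
14 | 2,2-ethylenedioxy-8α-hydroxy-10βH-eremophil-11-en-9-one | C=C(C)[C@H]1C[C@@]2(C)[C@H](CC3(C[C@@H]2C)OCCO3)C(=O)[C@@H]1O | intermediate
15 | 2,2-ethylenedioxy-8α-tigloyloxy-10βH-eremophil-11-en-9-one | C=C(C)[C@H]1C[C@@]2(C)[C@H](CC3(C[C@@H]2C)OCCO3)C(=O)[C@@H]1OC(=O)/C(C)=C/C | intermediate
16 | 2,2-ethylenedioxy-9α-hydroxy-8α-tigloyloxy-10βH-eremophil-11-ene | C=C(C)[C@H]1C[C@@]2(C)[C@H](CC3(C[C@@H]2C)OCCO3)[C@H](O)[C@@H]1OC(=O)/C(C)=C/C | intermediate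
17 | 2,2-ethylenedioxy-9α-senecioyloxy-8α-tigloyloxy-10βH-eremophil-11-ene | C=C(C)[C@H]1C[C@@]2(C)[C@H](CC3(C[C@@H]2C)OCCO3)[C@H](OC(=O)C=C(C)C)[C@@H]1OC(=O)/C(C)=C/C | intermediate
18 | CNP0181050.1 | C=C(C)[C@H]1C[C@@]2(C)[C@H](CC(=O)C[C@@H]2C)[C@H](OC(=O)C=C(C)C)[C@@H]1OC(=O)/C(C)=C/C | target

## Step count and risks

Total step count: 14. Longest linear sequence: 14 steps (1 to 18).

Steps most likely to fail:

1. Step 3 (Diels–Alder). What may go wrong: bond formation at the congested C5–C10 junction may be slow, the dioxolane oxygens may compete with the enal for the boron centre, the silyl enol ether may be lost to acid, and a diene face preference opposed to the catalyst may erode endo or face selectivity. Fallback, setting out from 4 and 5 and coming back at 6: give up catalyst control and use the C9 stereocentre as a built-in resolving handle. The cycloaddition is promoted by achiral MeAlCl2 in CH2Cl2 at −78 °C (or run under high pressure without promoter). The two endo adducts, 6 and the ring A antipodal endo adduct F1, differ in the relation of ring A to C9 and are diastereomers. They are separated by chromatography, 6 goes on to step 4 and F1 is discarded.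

2. Step 10 (carbonyl-ene). What may go wrong: the two chair-like closures of the forming cis-decalin may be poorly discriminated, and the alternative chair would invert both C7 and C8. The Lewis acid may also ionise the C2 ketal, with Prins capture by the prenyl group, and the dicarbonyl may hydrate and stall. Fallback, setting out from 10 and coming back at 14: replace the ene donor by an allylsilane, which is far more nucleophilic and closes the ring by a Hosomi–Sakurai addition under conditions that leave the ketal alone.
   - Aldehyde 10 is olefinated with the ylide from [1-methyl-2-(trimethylsilyl)ethyl]triphenylphosphonium iodide and n-BuLi to give the 2-methylallylsilane F2 (alkene geometry immaterial).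
   - Ethylene glycol with PPTS, as in step 8 but with the weaker acid, gives the allylsilane ketal diol F3.
   - Swern oxidation as in step 9 gives the allylsilane keto aldehyde F4.
   - MgBr2·OEt2 in CH2Cl2 at −40 °C (or catalytic fluoride) makes C7 add to C8 with loss of the silyl group from C12, which leaves the isopropenyl group and gives 14.
   - The later, more product-like transition state of this stepwise addition should favour the all-equatorial steroid-like chair more strongly.

3. Step 9 (double Swern oxidation). What may go wrong: the second oxidation may be incomplete, a methylthiomethyl ether may form at the primary hydroxyl, and the amine base may epimerise C10 once the C9 ketone is present. Fallback, setting out from 12 and coming back at 13: differentiate the two hydroxyls and oxidise them one at a time under neutral conditions.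
   - TBSCl and imidazole silylate the primary hydroxyl to give the C8 silyl ether F5.
   - Dess–Martin periodinane oxidises C9 to give the silyloxy ketone F6.
   - HF·pyridine in THF frees the hydroxy ketone F7.
   - A second Dess–Martin oxidation of the α-ketol gives 13, with no amine base at any stage.

## Further compounds

F1 | step 3 | (1S,2R,6R)-2-[(4S)-2,2-dimethyl-1,3-dioxolan-4-yl]-1,6-dimethyl-4-(triisopropylsilyloxy)cyclohex-3-ene-1-carbaldehyde (ring A antipodal endo adduct) | O=C[C@]1(C)[C@@H](C=C(O[Si](C(C)C)(C(C)C)C(C)C)C[C@H]1C)[C@H]2COC(C)(C)O2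
F2 | step 10 | 2-methylallylsilane, C5–CH2CH=C(CH3)CH2SiMe3, otherwise as 11 | C[Si](C)(C)CC(C)=CC[C@@]1(C)[C@H](C=C(O[Si](C(C)C)(C(C)C)C(C)C)C[C@@H]1C)[C@H]2COC(C)(C)O2
F3 | step 10 | allylsilane C2 ethylene ketal, C8,C9-diol | C[Si](C)(C)CC(C)=CC[C@@]1(C)[C@H](CC2(C[C@@H]1C)OCCO2)[C@H](O)CO
F4 | step 10 | allylsilane C9-keto-C8-aldehyde | C[Si](C)(C)CC(C)=CC[C@@]1(C)[C@H](CC2(C[C@@H]1C)OCCO2)C(=O)C=O
F5 | step 9 | C8 tert-butyldimethylsilyl ether of 12 | CC(C)=CC[C@@]1(C)[C@H](CC2(C[C@@H]1C)OCCO2)[C@H](O)CO[Si](C)(C)C(C)(C)C
F6 | step 9 | C9 ketone, C8 tert-butyldimethylsilyl ether | CC(C)=CC[C@@]1(C)[C@H](CC2(C[C@@H]1C)OCCO2)C(=O)CO[Si](C)(C)C(C)(C)C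
F7 | step 9 | C9 ketone, C8 primary alcohol | CC(C)=CC[C@@]1(C)[C@H](CC2(C[C@@H]1C)OCCO2)C(=O)CO
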